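## Structural features

38 is a cis-fused hydrindanone: a cyclohexane (C1, C2, C6, C7, C8, C9) and a cyclopentanone (C2, C3, C4, C5, C6) share the C2–C6 bond, with an exocyclic methylene on C1 and the ketone at C4. Six contiguous ring stereocentres (C5, C6, C2, C7, C8, C9) are flanked by two exocyclic ones, the C10 carbinol of the 1-acetoxyethyl group on C5 and the quaternary C11 of the methyl glycidate on C7; a ninth lies in the 2-methylbutanoate on O9, which the SMILES defines as R. On the six-membered ring the C2–C3, C6–C5 and C7–C11 bonds and O8 all lie on one face (β) and only O9 on the other (α); H2, H6 and H5 are mutually cis, so the C5 side chain sits on the concave face next to C7. Fragile groups are the β-acetoxy ketone (E1cB loss of acetate, epimerisation at C5), the terminal epoxide of the α,β-epoxy ester, the 1,1-disubstituted alkene, the (E)-3-methylpent-2-enoate (geometric scrambling, deconjugation) and the α-stereocentre of the 2-methylbutanoate. The real difficulty is the all-cis C2/C6/C7/C8 array together with the two stereocentres outside any ring (C10, C11), and the need to place three different acyl groups on O8, O9 and O10 although O8 must first serve as a tether. The key step exploits the cis-1,4 relationship of O8 and the C2 side chain across C6–C7: a two-carbon radical tether on O8 and an alkyne tether on C2 can only reach the β-face of a C6=C7 double bond, so C7–C11 and C6–C5 form cis to each other and to both tethers.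

## Logic of the disconnections

38 ⇒ 37 ⇒ 36. The O10–acetyl bond and then the C5–H bond are cut last, turning C5 into the spiro carbon of an α,β-epoxy ketone. The β-acetoxy ketone is the most base-sensitive unit and C5 is a kinetic centre, so both are made at the very end. The forward opening must spare the glycidate and the enoate, and the proton must arrive on the convex α-face (the face of H2 and H6), not on the face that carried the tethers.

36 ⇒ 34 ⇒ 33 ⇒ 32 ⇒ 31. The O9–acyl bond (from 35) is cut, then the C5–O/C10–O bonds of the epoxide, giving an E-allylic alcohol with a β-hydroxyl at C4. C10 is exocyclic and any reagent approaching an E-ethylidene from the open α-face would give the wrong C10 epimer; a hydroxyl-directed epoxidation from the β-face gives 10S. This demands a single alkene geometry and a single C4 configuration in 31.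

31 ⇒ 30 ⇒ 28 ⇒ 26. The O8–acyl bond (from 29) and the C12–OMe bond are cut and O8 is reconnected to C12 as a γ-lactone. The lactone ties O8 up until the glycidate is complete and makes C11 part of a rigid ring. The forward opening must trap the hydroxy ester before it relactonises.

26 ⇒ 23 ⇒ 21. The C11–O bond and then the C11–C13 bond are cut. Epoxidising an α-methylene lactone would put oxygen on the open face of the lactone, anti to C6, which is the C11 epimer of 38; so the order is reversed. C13 goes in first, then a halogen enters on the open face and is displaced with inversion by the C13 oxygen. The halogenation must be face-selective and closure must beat retro-aldol.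

21 ⇒ 20 ⇒ 19 ⇒ 17. Functional-group changes only: the lactone carbonyl comes from the acetal carbon and the β-C4 alcohol from an E-enone. One oxidation of 17 erases three uncontrolled elements (acetal epimers, C4 epimers and, after equilibration, the ethylidene geometry), which is why C4 is left as a free hydroxyl rather than a silyl ether.

17 ⇒ 16 (key step). The C7–C11 and C5–C6 bonds are cut, opening the acetal ring and the cyclopentane. This removes two rings and two stereocentres and leaves a monocyclic cyclohexene whose only stereochemical requirement is O8 cis to the C2 chain and trans to O9.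

16 ⇒ 14 ⇒ 13 ⇒ 11. The C4–C5 bond (15 added to an aldehyde), then the ester-to-aldehyde change, then the acetal C–O and C–Br bonds (12 and a bromonium source on O8–H) are cut. The radical precursor is assembled last, so the alkyl bromide meets only a hydride and a Grignard reagent at −78 °C.

11 ⇒ 10 ⇒ 9 ⇒ 8 ⇒ 7. The C8–O bond is cut with inversion, back to a cis-diol acetonide. The cis-diol comes from the chiral pool with C9 already correct; inverting C8 makes O8 cis to the C2 chain and, through the ester left on O8, differentiates the two hydroxyls so that O9 can be silylated. The forward substitution must occur at C8 and not at C9.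

7 ⇒ 4 + 5. The C2–C3 bond is cut as a [3,3] shift of a ketene acetal on the exocyclic CH2–O. One step makes the C2 stereocentre, the two-carbon chain at the right oxidation level and the exocyclic methylene, while C6=C7 stays where the cascade needs it. It requires attack anti to the acetonide. A Stork–Danheiser entry from a 5-substituted vinylogous ester was set aside for two reasons. That ester is racemic. Its trans alkylation followed by α′-oxidation and reduction would also place O8 and O9 on the wrong faces relative to C2.

4 ⇒ 2 ⇒ 1. The C1–CH2OH bond is cut to a vinyl bromide and the acetonide to the enantiopure diol 1, which supplies all six ring carbons, C9 in its final configuration and the absolute stereochemistry.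

## Other disconnections considered

Alternative 1: The cut is the C1–C9 bond. Forward, Ni(cod)2/PBu3 and Et3SiH would couple the ethynyl group on C2 of ynal A1 with its C9 aldehyde and close the six-membered ring as A2, the alkyne terminus becoming the methylene and O9 emerging as a triethylsilyl ether.
- In favour: the methylene and O9 appear together late, so the 1,1-disubstituted alkene never passes through radical, chromium or enolate steps. On this point it is better than the chosen plan. It is also more convergent.
- Against: A1 already carries the β-acetoxy ketone and the epimerisable C5, and its ketone competes with the aldehyde for nickel. The aldehyde is α to the C8 oxygen and can epimerise. The C9 configuration would rest on 1,2-induction in the oxanickelacycle, not on a tether. The C6–C7 bond would have to be set between two separate rings before any six-membered template exists, whereas the chosen plan sets C6 and C7 in the ring-forming step itself.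
- Step economy: after A2 about as short as the chosen endgame; before A1 longer.

Alternative 2: The cuts are C6–C7 and C5–C10. Forward, irradiation of dioxinone A3 would add its enone alkene across the cyclopentene to give cyclobutane A4, and a later retro-aldol opening would release a C5 acetyl group and a C7 carboxyl carbon.
- In favour: like the chosen plan it makes two bonds and the six-membered ring in one step (equal). The cyclobutane forces C5–C10 and C6–C7 cis, so the contra-thermodynamic C5 configuration is built in, not left to a kinetic protonation; here it is better.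
- Against: after fragmentation C10 is a ketone that needs a stereoselective reduction, C7 becomes an enolisable CH, and C13 and the oxirane are still missing. C1 is a ketal whose unmasking gives a ketone flanked by the ring-fusion C2–H and the C9 oxygen, so methylenation risks epimerisation and β-elimination. The heavily oxygenated tether of A3 is long to make.
- Step economy: worse than the chosen plan on both sides of the key step.

Alternative 3: The cut is C5–C6, made by a 1,2-shift after a Diels–Alder construction of a cis-decalin. Forward, hydroxy mesylate A5 with base or Et2AlCl would shift C6 from C10 to C5 to give acetylcyclopentane A6.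
- In favour: the migration is stereospecific (inversion at C5), so C5 is set as reliably as, or more reliably than, by protonation. The cis ring fusion comes cheaply from the cycloaddition.
- Against: A6 has a bare CH2 at C1 and a C8=C9 alkene, so O8, O9 (trans) and the methylene would all have to be introduced afterwards with no handle at C1. C10 is again a ketone. C11 sits on an open chain, so the glycidate would be made without ring control.
- Step economy: clearly longer after the key step; the chosen plan has C1, O8 and O9 in place beforehand.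

Key step: step 11

## Remarks before the steps

- Atom numbers are those of the skeleton of 38 (C1 methylene-bearing ring carbon, C2/C6 ring fusion, C4 ketone, C10 carbinol, C11 oxirane carbon, C12 ester carbon, C13 oxirane CH2). β is the face of the six-membered ring that carries the C2–C3 bond, α the other face.
- C4 in 16 and 17, the acetal carbon in 13–17 and the ethylidene geometry in 17 and 18 are spectator elements erased in step 12. They are carried as mixtures and written without descriptors.
- Diol 1 and (R)-2-methylbutanoic acid 35 are assumed purchasable in enantiopure form.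

## Route

Step 1
Reactants: 1 (1S,2S)-3-bromocyclohexa-3,5-diene-1,2-diol
Product: 2 bromodiene acetonide
Conditions: 2,2-dimethoxypropane, p-TsOH (cat.), acetone, 0 °C to rt
Reagents that add atoms: 2,2-dimethoxypropane, COC(C)(C)OC
Why: Acid-catalysed transacetalisation closes the cis-diol to a dioxolane, which also blocks the α-face of the diene for step 3; no stereocentre is touched.

Step 2
Reactants: 2 bromodiene acetonide
Product: 4 dienylmethanol acetonide, via vinyllithium 3 (not isolated)
Conditions: t-BuLi (2.1 equiv), Et2O, −78 °C; CH2O gas (from cracked paraformaldehyde), −78 to −20 °C; H2O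
Reagents that add atoms: formaldehyde, C=O
Why: Bromine–lithium exchange on the vinyl bromide followed by addition to formaldehyde; the sp2 carbanion cannot expel the neighbouring acetal oxygen in a six-membered ring, and no stereocentre is involved.

Step 3
Reactants: 4 dienylmethanol acetonide; 5 triethyl orthoacetate
Product: 7 ethyl ester acetonide (C1 methylene; C2 β-CH2CO2Et), via ketene acetal 6 (not isolated)
Conditions: 5 as solvent, EtCO2H (cat.), 125 °C, EtOH distilled off
Reagents that add atoms: none
Why: Johnson–Claisen rearrangement: orthoester exchange and loss of ethanol give 6, whose [3,3] shift forms C2–C3 and moves C1=C2 to the exocyclic position while C6=C7 stays; the new C2 centre is set by delivery to the β-face, anti to the α-dioxolane.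

Step 4
Reactants: 7 ethyl ester acetonide
Product: 8 cis-diol ester (C8 and C9 α-OH)
Conditions: AcOH/H2O (4:1), 40 °C
Reagents that add atoms: none
Why: Mild hydrolysis of the isopropylidene acetal; ester, skipped diene and stereocentres are unaffected.

Step 5
Reactants: 8 cis-diol ester
Product: 9 C8 β-(4-nitrobenzoate) with C9 α-OH
Conditions: PPh3, DIAD, 4-nitrobenzoic acid, THF, 0 °C to rt
Reagents that add atoms: 4-nitrobenzoic acid, OC(=O)c1ccc(cc1)[N+](=O)[O-]
Why: Mitsunobu reaction of a cis-1,2-diol via its dioxaphosphorane gives a trans hydroxy ester by SN2 attack of carboxylate at one carbon. Attack is expected at the cyclohexenyl carbon C8, because β-approach to C9 is shielded by the β side chain on C2 and by the fully substituted C1. C8 is inverted and C9 keeps its α-OH.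

Step 6
Reactants: 9 hydroxy nitrobenzoate
Product: 10 C9 α-OTBS nitrobenzoate
Conditions: TBSOTf, 2,6-lutidine, CH2Cl2, −40 to 0 °C
Reagents that add atoms: tert-butyldimethylsilyl triflate, CC(C)(C)[Si](C)(C)OS(=O)(=O)C(F)(F)F
Why: The triflate silylates the hindered C9 hydroxyl; this ether must last until step 22.

Step 7
Reactants: 10 silyl ether nitrobenzoate
Product: 11 allylic alcohol (C8 β-OH; C9 α-OTBS)
Conditions: K2CO3 (0.3 equiv), EtOH, 0 °C
Reagents that add atoms: none
Why: Base-catalysed ethanolysis of the activated aryl ester; ethanol leaves the ethyl ester unchanged, and the low temperature limits 1,2-silyl migration.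

Step 8
Reactants: 11 allylic alcohol; 12 ethyl vinyl ether
Product: 13 bromoacetal ester
Conditions: NBS, 12 (3 equiv), CH2Cl2, −40 to 0 °C
Reagents that add atoms: N-bromosuccinimide, BrN1C(=O)CCC1=O
Why: Bromoetherification of the enol ether (the Ueno–Stork precursor): the electron-rich vinyl ether takes up bromine far faster than the two other alkenes and O8 traps the oxocarbenium ion; both acetal epimers form.

Step 9
Reactants: 13 bromoacetal ester
Product: 14 bromoacetal aldehyde
Conditions: iBu2AlH (1.1 equiv), CH2Cl2, −78 °C; aq. potassium sodium tartrate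
Reagents that add atoms: none
Why: Partial ester reduction through the aluminium hemiacetal, which is stable at −78 °C; the primary bromide and the acetal are inert.

Step 10
Reactants: 14 bromoacetal aldehyde; 15 1-propynylmagnesium bromide
Product: 16 cyclohexenyl bromoacetal with a 2-hydroxypent-3-ynyl chain on C2
Conditions: THF, −78 to −20 °C; H2O
Reagents that add atoms: none
Why: 1,2-Addition of the alkynyl Grignard reagent to the aldehyde; the alkyl bromide does not react at this temperature; both C4 epimers are accepted.

Step 11
Reactants: 16 cyclohexenyl bromoacetal alkynol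
Product: 17 tricyclic ethylidenecyclopentane fused to a lactol ether
Conditions: Bu3SnH (1.3 equiv, syringe pump 6 h), AIBN (0.2 equiv), benzene (0.005 M), 80 °C
Reagents that add atoms: none
Why: The tributyltin radical abstracts bromine from 16, and the primary radical closes 5-exo-trig onto C7; the five-membered acetal ring can only be cis-fused, so C7–C11 forms cis to O8. The secondary C6 radical then closes 5-exo-dig onto the alkyne carbon C5 hanging from C2, which is possible only on the β-face and gives the cis-hydrindane. The σ-vinyl radical at C10 takes hydrogen from Bu3SnH and the tin radical carries the chain. The closest known reaction type is the Ueno–Stork haloacetal cyclisation run in tandem with a second exo closure onto an alkyne. C7 and C6 are the two new stereocentres, set by the O8 tether and the C2 tether respectively; because these are cis-1,4 across the alkene, no reagent control is needed. The step needs 5-exo over 6-endo attack at C7 (kinetically strongly preferred; the 6-exo alternative onto the C1 methylene is slower still). It also needs closure of the C6 radical before hydrogen capture, which slow addition of Bu3SnH and the substituent at C4 favour, and bromine abstraction in preference to stannyl addition to the alkyne. The free C4 hydroxyl tolerates tin radicals, and the acetal epimers, C4 epimers and ethylidene isomers of 17 do not matter because step 12 erases them.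

Step 12
Reactants: 17 tricyclic lactol ether
Product: 19 E-ethylidene enone lactone, via enone lactone E/Z mixture 18 (not isolated)
Conditions: CrO3, H2SO4, H2O (Jones), acetone, 0 °C, 20 min; then I2 (5 mol %), CH2Cl2, rt, daylight
Reagents that add atoms: water, O
Why: Jones oxidation hydrolyses the ethyl acetal, oxidises the lactol to the γ-lactone and the allylic C4 alcohol to the enone, removing the acetal and C4 epimers; iodine-catalysed equilibration should then give the more stable E isomer (methyl anti to the carbonyl).

Step 13
Reactants: 19 E-enone lactone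
Product: 20 allylic alcohol (C4 β-OH)
Conditions: NaBH4, CeCl3·7H2O, MeOH/THF, −78 °C
Reagents that add atoms: none
Why: Luche 1,2-reduction; hydride should add from the convex α-face of the cis-hydrindane, giving the β-alcohol needed to direct step 20; the lactone is not reduced at −78 °C.

Step 14
Reactants: 20 allylic alcohol
Product: 21 C4 β-OTES lactone
Conditions: Et3SiCl, imidazole, DMF, 0 °C
Reagents that add atoms: chlorotriethylsilane, CC[Si](Cl)(CC)CC
Why: Silylation masks C4–OH for the enolate steps; triethylsilyl is chosen so that step 19 can remove it next to the C9 silyl ether.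

Step 15
Reactants: 21 silyl ether lactone
Product: 23 α-hydroxymethyl lactone, via lactone enolate 22 (not isolated)
Conditions: LiN(iPr)2 (1.2 equiv), THF, −78 °C; CH2O gas, −78 to −40 °C; H2O
Reagents that add atoms: formaldehyde, C=O
Why: Aldol addition of the lactone lithium enolate to monomeric formaldehyde installs C13; the C11 configuration is irrelevant because C11 is enolised again in step 16.

Step 16
Reactants: 23 α-hydroxymethyl lactone
Product: 26 spiro-epoxy lactone, via lactone dianion 24 (not isolated), via iodo alkoxide 25 (not isolated)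
Conditions: LiN(iPr)2 (2.3 equiv), THF, −78 to −40 °C; I2 (1.1 equiv), −78 °C; then 0 °C
Reagents that add atoms: none
Why: Fráter–Seebach-type dianion formation, C-iodination and Darzens-type closure: iodine should attack the enolate on the open face of the cis-fused lactone (anti to C6, whose C5 substituent overhangs the other face); the C13 alkoxide then displaces iodide with inversion, so the oxirane oxygen ends on the face syn to C6, as in 38.

Step 17
Reactants: 26 spiro-epoxy lactone
Product: 28 hydroxy methyl ester (C8 β-OH), via lithium carboxylate 27 (not isolated)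
Conditions: LiOH (1.1 equiv), THF/H2O, 0 °C; solvent removed; MeI, DMF, 0 °C
Reagents that add atoms: lithium hydroxide, [Li+].[OH-]; iodomethane, CI
Why: Saponification of the α-oxygenated lactone followed by SN2 methylation of the carboxylate avoids the acid under which a γ-hydroxy ester relactonises; 28 is used at once.

Step 18
Reactants: 28 hydroxy methyl ester; 29 (E)-3-methylpent-2-enoic acid
Product: 30 C8 enoate
Conditions: 2,4,6-trichlorobenzoyl chloride, Et3N, toluene, rt; then 28, DMAP, 0 °C to rt
Reagents that add atoms: none
Why: Yamaguchi esterification through the mixed anhydride acylates the hindered C8 hydroxyl without generating a vinylketene, so the E geometry and the conjugation of the acid are kept.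

Step 19
Reactants: 30 C8 enoate
Product: 31 allylic alcohol (C4 β-OH) with C9 OTBS
Conditions: HF·pyridine, pyridine, THF, 0 °C
Reagents that add atoms: none
Why: Buffered fluoride cleaves the secondary triethylsilyl ether much faster than the hindered tert-butyldimethylsilyl ether and leaves the esters and the oxirane alone.

Step 20
Reactants: 31 allylic alcohol
Product: 32 epoxy alcohol (C5–C10 oxirane, oxygen β)
Conditions: VO(acac)2 (5 mol %), t-BuOOH, CH2Cl2, 0 °C to rt
Reagents that add atoms: tert-butyl hydroperoxide, CC(C)(C)OO
Why: Hydroxyl-directed epoxidation: the vanadate ester of the β-C4 alcohol delivers oxygen to the β-face of the E-ethylidene, which sets C10 as S; the methylene and the enoate have no directing hydroxyl.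

Step 21
Reactants: 32 epoxy alcohol
Product: 33 α,β-epoxy ketone
Conditions: Dess–Martin periodinane, NaHCO3, CH2Cl2, 0 °C to rt
Reagents that add atoms: none
Why: Buffered Dess–Martin oxidation gives the epoxy ketone without acid-promoted opening of either oxirane.

Step 22
Reactants: 33 epoxy ketone
Product: 34 C9 α-alcohol
Conditions: HF·pyridine, THF, 0 °C to rt
Reagents that add atoms: none
Why: Fluoride desilylation under mildly acidic conditions, under which acyl migration from O8 to O9 is slow.

Step 23
Reactants: 34 C9 alcohol; 35 (R)-2-methylbutanoic acid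
Product: 36 diester epoxy ketone
Conditions: EDC·HCl, DMAP (0.2 equiv), CH2Cl2, 0 °C to rt
Reagents that add atoms: none
Why: Steglich-type carbodiimide esterification; no ketene is formed, so the α-stereocentre of 35 is retained.

Step 24
Reactants: 36 diester epoxy ketone
Product: 37 β-hydroxy ketone (C5 R, C10 S)
Conditions: SmI2 (2.2 equiv), THF/MeOH (4:1), −90 °C, 5 min; pH 7 buffer
Reagents that add atoms: none
Why: Reductive opening of the α,β-epoxy ketone: the ketyl cleaves the C5–O bond and methanol protonates the samarium enolate on the convex α-face, placing H5 cis to H6 and the side chain on the β-face. At −90 °C without HMPA the epoxy ester and the enoate should survive, and C10 is not touched.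

Step 25
Reactants: 37 β-hydroxy ketone
Product: 38 CNP0251769.2
Conditions: Ac2O, pyridine, DMAP (5 mol %), CH2Cl2, 0 °C
Reagents that add atoms: acetic anhydride, CC(=O)OC(C)=O
Why: Acetylation under mild, cold conditions to avoid E1cB loss of the new acetate and epimerisation at C5.

## Compound list

1 | (1S,2S)-3-bromocyclohexa-3,5-diene-1,2-diol | BrC1=CC=C[C@H](O)[C@@H]1O | starting material
2 | bromodiene acetonide, (3aS,7aS)-4-bromo-2,2-dimethyl-3a,7a-dihydro-1,3-benzodioxole | BrC1=CC=C[C@@H]2OC(C)(C)O[C@H]12 | intermediate
3 | vinyllithium (2 with Li in place of Br) | [Li]C1=CC=C[C@@H]2OC(C)(C)O[C@H]12 | intermediate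
4 | dienylmethanol acetonide (2 with CH2OH in place of Br) | OCC1=CC=C[C@@H]2OC(C)(C)O[C@H]12 | intermediate
5 | triethyl orthoacetate | CC(OCC)(OCC)OCC | starting material
6 | ketene acetal (1-ethoxyvinyl ether of 4) | C=C(OCC)OCC1=CC=C[C@@H]2OC(C)(C)O[C@H]12 | intermediate
7 | ethyl ester acetonide: C1 methylene, C2 β-CH2CO2Et, C6=C7, C8/C9 α-O,O-isopropylidene | C=C1[C@@H](CC(=O)OCC)C=C[C@@H]2OC(C)(C)O[C@H]12 | intermediate
8 | cis-diol ester: as 7 with C8 α-OH and C9 α-OH | C=C1[C@@H](CC(=O)OCC)C=C[C@H](O)[C@@H]1O | intermediate
9 | C8 β-(4-nitrobenzoyloxy), C9 α-hydroxy ester | C=C1[C@@H](CC(=O)OCC)C=C[C@@H](OC(=O)c2ccc(cc2)[N+](=O)[O-])[C@@H]1O | intermediate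
10 | C8 β-(4-nitrobenzoyloxy), C9 α-OTBS ester | C=C1[C@@H](CC(=O)OCC)C=C[C@@H](OC(=O)c2ccc(cc2)[N+](=O)[O-])[C@@H]1O[Si](C)(C)C(C)(C)C | intermediate
11 | allylic alcohol: C8 β-OH, C9 α-OTBS, C2 β-CH2CO2Et | C=C1[C@@H](CC(=O)OCC)C=C[C@@H](O)[C@@H]1O[Si](C)(C)C(C)(C)C | intermediate
12 | ethyl vinyl ether | C=COCC | starting material
13 | bromoacetal ester: C8 β-OCH(OEt)CH2Br (both acetal epimers) | C=C1[C@@H](CC(=O)OCC)C=C[C@@H](OC(OCC)CBr)[C@@H]1O[Si](C)(C)C(C)(C)C | intermediate
14 | bromoacetal aldehyde: C2 β-CH2CHO | C=C1[C@@H](CC=O)C=C[C@@H](OC(OCC)CBr)[C@@H]1O[Si](C)(C)C(C)(C)C | intermediate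
15 | 1-propynylmagnesium bromide | CC#C[Mg]Br | starting material
16 | radical precursor: cyclohexenyl bromoacetal with C2 β-CH2CH(OH)C≡CCH3 (C4 epimers), C9 α-OTBS | C=C1[C@@H](CC(O)C#CC)C=C[C@@H](OC(OCC)CBr)[C@@H]1O[Si](C)(C)C(C)(C)C | intermediate
17 | tricyclic ethylidenecyclopentane fused to a lactol ethyl ether: H2, H6, H7, H8 all α; C4 OH (epimers); C9 α-OTBS | C=C1[C@H]2CC(O)C(=CC)[C@H]2[C@H]3CC(OCC)O[C@H]3[C@@H]1O[Si](C)(C)C(C)(C)C | intermediate
18 | ethylidene enone γ-lactone, E/Z mixture | C=C1[C@H]2CC(=O)C(=CC)[C@H]2[C@H]3CC(=O)O[C@H]3[C@@H]1O[Si](C)(C)C(C)(C)C | intermediate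
19 | (E)-ethylidene enone γ-lactone | C=C1[C@H]2CC(=O)/C(=C/C)[C@H]2[C@H]3CC(=O)O[C@H]3[C@@H]1O[Si](C)(C)C(C)(C)C | intermediate
20 | allylic alcohol lactone, C4 β-OH, E-ethylidene | C=C1[C@H]2C[C@@H](O)/C(=C/C)[C@H]2[C@H]3CC(=O)O[C@H]3[C@@H]1O[Si](C)(C)C(C)(C)C | intermediate
21 | C4 β-OTES lactone | C=C1[C@H]2C[C@@H](O[Si](CC)(CC)CC)/C(=C/C)[C@H]2[C@H]3CC(=O)O[C@H]3[C@@H]1O[Si](C)(C)C(C)(C)C | intermediate
22 | lithium enolate of lactone 21 | C=C1[C@H]2C[C@@H](O[Si](CC)(CC)CC)/C(=C/C)[C@H]2[C@H]3C=C(O[Li])O[C@H]3[C@@H]1O[Si](C)(C)C(C)(C)C | intermediate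
23 | α-hydroxymethyl lactone (C13 expected on the open face) | C=C1[C@H]2C[C@@H](O[Si](CC)(CC)CC)/C(=C/C)[C@H]2[C@H]3[C@H](CO)C(=O)O[C@H]3[C@@H]1O[Si](C)(C)C(C)(C)C | intermediate
24 | dilithium enolate alkoxide of 23 | C=C1[C@H]2C[C@@H](O[Si](CC)(CC)CC)/C(=C/C)[C@H]2[C@H]3C(CO[Li])=C(O[Li])O[C@H]3[C@@H]1O[Si](C)(C)C(C)(C)C | intermediate
25 | α-iodo lactone lithium alkoxide (iodine on the open face) | C=C1[C@H]2C[C@@H](O[Si](CC)(CC)CC)/C(=C/C)[C@H]2[C@H]3[C@@](I)(CO[Li])C(=O)O[C@H]3[C@@H]1O[Si](C)(C)C(C)(C)C | intermediate
26 | spiro-epoxy γ-lactone (oxirane oxygen syn to C6) | C=C1[C@H]2C[C@@H](O[Si](CC)(CC)CC)/C(=C/C)[C@H]2[C@H]3[C@]4(CO4)C(=O)O[C@H]3[C@@H]1O[Si](C)(C)C(C)(C)C | intermediate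
27 | lithium glycidate with free C8 β-OH | C=C1[C@H]2C[C@@H](O[Si](CC)(CC)CC)/C(=C/C)[C@H]2[C@@H]([C@@]3(C(=O)O[Li])CO3)[C@@H](O)[C@@H]1O[Si](C)(C)C(C)(C)C | intermediate
28 | methyl glycidate with free C8 β-OH | C=C1[C@H]2C[C@@H](O[Si](CC)(CC)CC)/C(=C/C)[C@H]2[C@@H]([C@@]3(C(=O)OC)CO3)[C@@H](O)[C@@H]1O[Si](C)(C)C(C)(C)C | intermediate
29 | (E)-3-methylpent-2-enoic acid | CC/C(C)=C/C(=O)O | starting material
30 | C8 (E)-3-methylpent-2-enoate, C4 OTES, C9 OTBS | C=C1[C@H]2C[C@@H](O[Si](CC)(CC)CC)/C(=C/C)[C@H]2[C@@H]([C@@]3(C(=O)OC)CO3)[C@@H](OC(=O)/C=C(\C)CC)[C@@H]1O[Si](C)(C)C(C)(C)C | intermediate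
31 | allylic alcohol: C4 β-OH, E-ethylidene, C9 OTBS | C=C1[C@H]2C[C@@H](O)/C(=C/C)[C@H]2[C@@H]([C@@]3(C(=O)OC)CO3)[C@@H](OC(=O)/C=C(\C)CC)[C@@H]1O[Si](C)(C)C(C)(C)C | intermediate
32 | epoxy alcohol: C5–C10 oxirane with β-oxygen, C10 S, C4 β-OH | C=C1[C@H]2C[C@@H](O)[C@@]3(O[C@H]3C)[C@H]2[C@@H]([C@@]4(C(=O)OC)CO4)[C@@H](OC(=O)/C=C(\C)CC)[C@@H]1O[Si](C)(C)C(C)(C)C | intermediate
33 | α,β-epoxy ketone, C9 OTBS | C=C1[C@H]2CC(=O)[C@@]3(O[C@H]3C)[C@H]2[C@@H]([C@@]4(C(=O)OC)CO4)[C@@H](OC(=O)/C=C(\C)CC)[C@@H]1O[Si](C)(C)C(C)(C)C | intermediate
34 | α,β-epoxy ketone, C9 α-OH | C=C1[C@H]2CC(=O)[C@@]3(O[C@H]3C)[C@H]2[C@@H]([C@@]4(C(=O)OC)CO4)[C@@H](OC(=O)/C=C(\C)CC)[C@@H]1O | intermediate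
35 | (R)-2-methylbutanoic acid | CC[C@@H](C)C(=O)O | starting material
36 | α,β-epoxy ketone with both ring esters | C=C1[C@H]2CC(=O)[C@@]3(O[C@H]3C)[C@H]2[C@@H]([C@@]4(C(=O)OC)CO4)[C@@H](OC(=O)/C=C(\C)CC)[C@@H]1OC(=O)[C@H](C)CC | intermediate
37 | β-hydroxy ketone (deacetyl target) | C=C1[C@H]2CC(=O)[C@@H]([C@H](C)O)[C@H]2[C@@H]([C@@]3(C(=O)OC)CO3)[C@@H](OC(=O)/C=C(\C)CC)[C@@H]1OC(=O)[C@H](C)CC | intermediate
38 | CNP0251769.2 | C=C1[C@H]2CC(=O)[C@@H]([C@H](C)OC(C)=O)[C@H]2[C@@H]([C@@]2(C(=O)OC)CO2)[C@@H](OC(=O)/C=C(\C)CC)[C@@H]1OC(=O)[C@H](C)CC | target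

## Step count and least certain steps

Total: 25 steps. Longest linear sequence: 25 steps, from 1.

Step 11 (key step). The most likely failure is hydrogen capture by the C6 radical before the slower 5-exo-dig closure, or stannyl-radical addition to the alkyne, both of which grow with the tin hydride concentration. Fallback: replace the reductive chain by an iodine atom-transfer chain, which contains no hydrogen donor. It sets out from 16: NaI in acetone exchanges the halide to give the iodoacetal alkynol F1. Et3B/air or (Bu3Sn)2 with a sunlamp in benzene then runs the same two closures; premature iodine capture at C6 is reversible, whereas iodine capture by the vinyl radical is not, so the material is funnelled to the vinyl iodide tricycle F2. Hydrodeiodination with Bu3SnH and Pd(PPh3)4 (a zerovalent palladium complex) returns to the route at 17.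

Step 5. Poor regiocontrol in the opening of the dioxaphosphorane (substitution at C9, or SN2′ attack at C6) or collapse to a vinyl epoxide is the risk, because both hydroxyls are allylic. Fallback: differentiate the hydroxyls before the Claisen step, so that the Mitsunobu reaction later meets a single alcohol. It sets out from 1:
- Et3SiCl/imidazole at −20 °C should silylate the less hindered hydroxyl remote from bromine, giving the C8 triethylsilyl ether F3.
- TBSOTf/2,6-lutidine gives the bis-silyl bromodiene F4.
- t-BuLi then formaldehyde gives the bis-silyl dienylmethanol F5.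
- Johnson–Claisen rearrangement with 5 gives the bis-silyl ester F6, the β-face being open anti to both silyloxy groups.
- PPTS in EtOH removes only the triethylsilyl group to give the C8 α-alcohol F7.
- An ordinary Mitsunobu inversion with 4-nitrobenzoic acid returns to the route at 10.

Step 16. Iodination on the wrong face, or retro-aldol loss of formaldehyde from the alkoxide before closure, would give the C11 epimer or return 21. Fallback: introduce oxygen first and carbon second, so that the open-face preference again places oxygen syn to C6. It sets out from 21: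
- LiN(iPr)2 then 2-(phenylsulfonyl)-3-phenyloxaziridine gives the α-hydroxy lactone F8 (hydroxyl on the open face).
- LiN(iPr)2 (2.3 equiv) then formaldehyde adds C13 on the open face and pushes the hydroxyl to the face of C6, giving the diol lactone F9.
- TsCl/pyridine gives the primary tosylate F10, and NaH in THF closes the oxirane with retention at C11, returning to the route at 26.

Step 17. The hydroxy ester can relactonise before or during the slow acylation of the hindered C8 hydroxyl, since the cis-fused γ-lactone is the thermodynamic sink. Fallback: acylate O8 while C12 is at the aldehyde level, where reclosure gives only a reversible lactol. It sets out from 26: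
- iBu2AlH at −78 °C gives the epoxy lactol F11.
- N,N-dimethylhydrazine opens it to the hydroxy hydrazone F12.
- Yamaguchi acylation with 29 gives the acylated hydrazone F13.
- Aqueous CuCl2 at pH 7 releases the glycidic aldehyde F14.
- NaClO2/NaH2PO4 with 2-methylbut-2-ene gives the glycidic acid F15, and Me3SiCHN2 returns to the route at 30.

Step 24. Over-reduction of the epoxy ester or the enoate by SmI2, protonation of the samarium enolate from the β-face, or retro-aldol cleavage of the samarium aldolate are the risks. Fallback: make the C10–O bond through boron without an epoxide or a one-electron reductant. It sets out from 31: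
- Dess–Martin oxidation gives the E-enone silyl ether F16.
- HF·pyridine gives the E-enone C9 alcohol F17.
- EDC/DMAP with 35 gives the E-enone diester F18.
- CuCl, NaOtBu, a chiral ferrocenyl bisphosphine, B2pin2 and MeOH add boron to C10 and protonate C5 on the α-face to give the β-boryl ketone F19. The ligand antipode must be the one that places boron on the β-face, against the substrate's own preference.
- NaBO3 oxidises the C–B bond with retention and returns to the route at 37.

## Further compounds

F1 | step 11 | iodoacetal alkynol (16 with I in place of Br) | C=C1[C@@H](CC(O)C#CC)C=C[C@@H](OC(OCC)CI)[C@@H]1O[Si](C)(C)C(C)(C)C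
F2 | step 11 | vinyl iodide tricycle (17 with I on C10) | C=C1[C@H]2CC(O)C(=C(C)I)[C@H]2[C@H]3CC(OCC)O[C@H]3[C@@H]1O[Si](C)(C)C(C)(C)C
F3 | step 5 | C8 triethylsilyl ether of diol 1 | BrC1=CC=C[C@H](O[Si](CC)(CC)CC)[C@@H]1O
F4 | step 5 | bis-silyl bromodiene (C8 OTES, C9 OTBS) | BrC1=CC=C[C@H](O[Si](CC)(CC)CC)[C@@H]1O[Si](C)(C)C(C)(C)C
F5 | step 5 | bis-silyl dienylmethanol | OCC1=CC=C[C@H](O[Si](CC)(CC)CC)[C@@H]1O[Si](C)(C)C(C)(C)C
F6 | step 5 | bis-silyl ester (C2 β-CH2CO2Et, C8 α-OTES, C9 α-OTBS) | C=C1[C@@H](CC(=O)OCC)C=C[C@H](O[Si](CC)(CC)CC)[C@@H]1O[Si](C)(C)C(C)(C)C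
F7 | step 5 | C8 α-alcohol, C9 α-OTBS ester | C=C1[C@@H](CC(=O)OCC)C=C[C@H](O)[C@@H]1O[Si](C)(C)C(C)(C)C
F8 | step 16 | α-hydroxy lactone (hydroxyl on the open face) | C=C1[C@H]2C[C@@H](O[Si](CC)(CC)CC)/C(=C/C)[C@H]2[C@H]3[C@H](O)C(=O)O[C@H]3[C@@H]1O[Si](C)(C)C(C)(C)C
F9 | step 16 | α-hydroxy-α-hydroxymethyl lactone (hydroxyl syn to C6) | C=C1[C@H]2C[C@@H](O[Si](CC)(CC)CC)/C(=C/C)[C@H]2[C@H]3[C@](O)(CO)C(=O)O[C@H]3[C@@H]1O[Si](C)(C)C(C)(C)C
F10 | step 16 | primary tosylate of F9 | C=C1[C@H]2C[C@@H](O[Si](CC)(CC)CC)/C(=C/C)[C@H]2[C@H]3[C@](O)(COS(=O)(=O)c4ccc(C)cc4)C(=O)O[C@H]3[C@@H]1O[Si](C)(C)C(C)(C)C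
F11 | step 17 | spiro-epoxy lactol | C=C1[C@H]2C[C@@H](O[Si](CC)(CC)CC)/C(=C/C)[C@H]2[C@H]3[C@]4(CO4)C(O)O[C@H]3[C@@H]1O[Si](C)(C)C(C)(C)C
F12 | step 17 | hydroxy N,N-dimethylhydrazone | C=C1[C@H]2C[C@@H](O[Si](CC)(CC)CC)/C(=C/C)[C@H]2[C@@H]([C@@]3(C=NN(C)C)CO3)[C@@H](O)[C@@H]1O[Si](C)(C)C(C)(C)C
F13 | step 17 | C8 enoate N,N-dimethylhydrazone | C=C1[C@H]2C[C@@H](O[Si](CC)(CC)CC)/C(=C/C)[C@H]2[C@@H]([C@@]3(C=NN(C)C)CO3)[C@@H](OC(=O)/C=C(\C)CC)[C@@H]1O[Si](C)(C)C(C)(C)C
F14 | step 17 | glycidic aldehyde | C=C1[C@H]2C[C@@H](O[Si](CC)(CC)CC)/C(=C/C)[C@H]2[C@@H]([C@@]3(C=O)CO3)[C@@H](OC(=O)/C=C(\C)CC)[C@@H]1O[Si](C)(C)C(C)(C)C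
F15 | step 17 | glycidic acid | C=C1[C@H]2C[C@@H](O[Si](CC)(CC)CC)/C(=C/C)[C@H]2[C@@H]([C@@]3(C(=O)O)CO3)[C@@H](OC(=O)/C=C(\C)CC)[C@@H]1O[Si](C)(C)C(C)(C)C
F16 | step 24 | E-enone, C9 OTBS | C=C1[C@H]2CC(=O)/C(=C/C)[C@H]2[C@@H]([C@@]3(C(=O)OC)CO3)[C@@H](OC(=O)/C=C(\C)CC)[C@@H]1O[Si](C)(C)C(C)(C)C
F17 | step 24 | E-enone, C9 α-OH | C=C1[C@H]2CC(=O)/C(=C/C)[C@H]2[C@@H]([C@@]3(C(=O)OC)CO3)[C@@H](OC(=O)/C=C(\C)CC)[C@@H]1O
F18 | step 24 | E-enone diester | C=C1[C@H]2CC(=O)/C(=C/C)[C@H]2[C@@H]([C@@]3(C(=O)OC)CO3)[C@@H](OC(=O)/C=C(\C)CC)[C@@H]1OC(=O)[C@H](C)CC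
F19 | step 24 | β-boryl ketone (pinacol boronate at C10) | C=C1[C@H]2CC(=O)[C@@H]([C@H](C)B3OC(C)(C)C(C)(C)O3)[C@H]2[C@@H]([C@@]4(C(=O)OC)CO4)[C@@H](OC(=O)/C=C(\C)CC)[C@@H]1OC(=O)[C@H](C)CC
A1 | alternative 1 | ynal: 2-ethynylcyclopentanone carrying the γ-lactone with a C9 aldehyde | C#C[C@H]1CC(=O)[C@@H]([C@H](C)OC(C)=O)[C@H]1[C@H]2CC(=O)O[C@H]2C=O
A2 | alternative 1 | tricyclic lactone with exocyclic methylene and C9 triethylsilyl ether | C=C1[C@H]2CC(=O)[C@@H]([C@H](C)OC(C)=O)[C@H]2[C@H]3CC(=O)O[C@H]3[C@@H]1O[Si](CC)(CC)CC
A3 | alternative 2 | 5-tethered 2,2,6-trimethyldioxinone cyclopentene | C1(OCCO1)([C@H]2C[C@H](O[Si](C)(C)C(C)(C)C)C=C2)[C@@H](O[Si](C)(C)C(C)(C)C)[C@H](O[Si](C)(C)C(C)(C)C)C3=C(C)OC(C)(C)OC3=O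
A4 | alternative 2 | cyclobutane photoadduct with fused dioxanone | C12(OCCO1)[C@H]3C[C@H](O[Si](C)(C)C(C)(C)C)[C@@H]4[C@H]3[C@]5(C(=O)OC(C)(C)O[C@]54C)[C@@H](O[Si](C)(C)C(C)(C)C)[C@@H]2O[Si](C)(C)C(C)(C)C
A5 | alternative 3 | cis-decalin with tertiary C10 carbinol and C5 mesylate | C1[C@H]2C[C@H](O[Si](C)(C)C(C)(C)C)[C@@H](OS(C)(=O)=O)[C@@](C)(O)[C@H]2[C@@H](CC(=O)OC)C=C1
A6 | alternative 3 | cis-hydrindene with C5 acetyl and C4 silyloxy | C1[C@H]2C[C@H](O[Si](C)(C)C(C)(C)C)[C@@H](C(C)=O)[C@H]2[C@@H](CC(=O)OC)C=C1
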